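## Retrosynthetic overview

1. Cut the C14–O ester between acid fragment A (upper cyclohexene half) and lactone fragment B, then open the seven-membered lactone of B (C2 acid + C15–OH); the lactone is closed last.
2. Each cyclohexane ring is ring B of a bicyclo[2.2.2]octene Diels–Alder adduct of α-phellandrene and a buta-2,3-dienoate: (R)-diene for fragment B, (S)-diene for fragment A.
3. Ozonolysis of the etheno bridge leaves CHO on C6 cis to the bought isopropyl (C7) and to the endo ester (C1–C2); the acetyl left on C9 is removed by Baeyer–Villiger oxidation and Pd/formate hydrogenolysis.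
4. CHO becomes the (E)-2-(silyloxymethyl)acrylate by Wittig reaction; the exocyclic methylene becomes the C10 diol (B), or, after iodolactonisation and decarboxylation, the C1'=C10' allylic alcohol (A).
5. Ring order: ring B of fragment B and ring B of fragment A (both by Diels–Alder), then the ε-lactone after the ester union.

Assumption: both enantiomers of α-phellandrene and the two allenoates are taken as purchasable, and the two silyloxymethyl Wittig ylides as stock reagents (one operation from commercial tert-butyl (triphenylphosphoranylidene)acetate). Locants: ring carbons C1 (bears carboxyl C2), C6 (bears C5), C7 (isopropyl), C8, C9, C10 (bears O and C14); C4 is the acrylate carbon carrying C3 (carboxyl) and C15 (CH2O); primed locants are used for fragment A.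

## Fragment B

Step 1
Reactants: 1 (R)-(−)-α-phellandrene; 2 tert-butyl buta-2,3-dienoate
Product: 3 endo adduct tert-butyl 7-isopropyl-5-methyl-3-methylidenebicyclo[2.2.2]oct-5-ene-2-carboxylate
Conditions: toluene, BHT (cat.), 110 °C, sealed tube, 2 equiv of 1
Reagents that add atoms: none
Why: Diels–Alder cycloaddition in which the allenoate adds anti to the isopropyl group, the ester-bearing carbon bonds to the diene terminus remote from the ring methyl ("para" orientation) and the ester sits endo, so C1 and C6 are set by the bought C7.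

Step 2
Reactants: 3 endo adduct
Product: 5 all-cis keto aldehyde, via ozonide 4 (not isolated)
Conditions: O3 (1.0 equiv, Sudan Red 7B end point), CH2Cl2, −78 °C; then PPh3, −78 °C → rt
Reagents that add atoms: ozone ([O-][O+]=O)
Why: Ozonolysis cleaves the electron-rich trisubstituted bridge alkene before the ester-deactivated 1,1-disubstituted methylene, leaving CHO on C6 (cis to isopropyl and ester because the bridge was syn to both) and acetyl on C9 without touching a stereocentre.

Step 3
Reactants: 5 all-cis keto aldehyde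
Product: 6 (E)-enoate
Conditions: ylide (1.3 equiv), toluene, 70 °C
Reagents that add atoms: tert-butyl 3-[(tert-butyldimethylsilyl)oxy]-2-(triphenylphosphoranylidene)propanoate (CC(C)(C)OC(=O)C(CO[Si](C)(C)C(C)(C)C)=P(c1ccccc1)(c1ccccc1)c1ccccc1)
Why: Wittig olefination with an α-substituted stabilised ylide takes the aldehyde in preference to the methyl ketone and gives the E alkene (ester trans to the ring), with C6 kept intact under non-basic conditions.

Step 4
Reactants: 6 (E)-enoate
Product: 7 C9 acetate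
Conditions: Me3SiOOSiMe3, TMSOTf (10 mol %), CH2Cl2, −40 °C
Reagents that add atoms: bis(trimethylsilyl) peroxide (C[Si](C)(C)OO[Si](C)(C)C)
Why: Baeyer–Villiger oxidation in which the secondary allylic C9 migrates with retention in preference to methyl, using a silyl peroxide that does not epoxidise the alkenes.

Step 5
Reactants: 7 C9 acetate
Product: 8 methylidene ester with C9 as CH2
Conditions: Pd(OAc)2 (5 mol %), PBu3 (20 mol %), HCO2NH4 (3 equiv), 1,4-dioxane, 80 °C
Reagents that add atoms: none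
Why: Tsuji-type formate hydrogenolysis: zerovalent palladium ionises the allylic acetate and hydride is delivered to the more substituted allyl terminus, so C9 becomes CH2 and the exocyclic methylene is kept.

Step 6
Reactants: 8 methylidene ester
Product: 9 C10/C14 diol
Conditions: OsO4 (2 mol %), NMO, acetone–H2O, 0 °C → rt
Reagents that add atoms: 4-methylmorpholine N-oxide (C[N+]1([O-])CCOCC1); water (O)
Why: Upjohn dihydroxylation attacks only the electron-rich methylene, from the equatorial face away from the axial C6 side chain and the C1 ester, which puts the C10 hydroxyl trans and CH2OH cis to the other ring substituents (the tert-butyl ester blocks γ-lactonisation).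

## Fragment A

Step 7
Reactants: 10 (S)-(+)-α-phellandrene; 11 methyl buta-2,3-dienoate
Product: 12 endo adduct methyl 7-isopropyl-5-methyl-3-methylidenebicyclo[2.2.2]oct-5-ene-2-carboxylate (enantiomeric series)
Conditions: toluene, BHT (cat.), 110 °C, sealed tube, 2 equiv of 10
Reagents that add atoms: none
Why: The same Diels–Alder cycloaddition (anti to isopropyl, "para", endo) in the mirror-image series fixes C6' relative to the bought C7'.

Step 8
Reactants: 12 endo adduct
Product: 14 all-cis keto aldehyde, via ozonide 13 (not isolated)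
Conditions: O3 (1.0 equiv, Sudan Red 7B end point), CH2Cl2, −78 °C; then PPh3, −78 °C → rt
Reagents that add atoms: ozone ([O-][O+]=O)
Why: Chemoselective ozonolysis of the trisubstituted bridge alkene gives CHO on C6' cis to the isopropyl group, as in step 2.

Step 9
Reactants: 14 all-cis keto aldehyde
Product: 15 (E)-enoate
Conditions: ylide (1.3 equiv), toluene, 70 °C
Reagents that add atoms: tert-butyl 3-[(tert-butyldiphenylsilyl)oxy]-2-(triphenylphosphoranylidene)propanoate (CC(C)(C)OC(=O)C(CO[Si](c1ccccc1)(c1ccccc1)C(C)(C)C)=P(c1ccccc1)(c1ccccc1)c1ccccc1)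
Why: Aldehyde-selective Wittig olefination with the stabilised ylide gives the E acrylate with C3' trans to the ring.

Step 10
Reactants: 15 (E)-enoate
Product: 16 C9' acetate
Conditions: Me3SiOOSiMe3, TMSOTf (10 mol %), CH2Cl2, −40 °C
Reagents that add atoms: bis(trimethylsilyl) peroxide (C[Si](C)(C)OO[Si](C)(C)C)
Why: Baeyer–Villiger oxidation with migration of the secondary allylic C9', as in step 4.

Step 11
Reactants: 16 C9' acetate
Product: 17 methylidene methyl ester with C9' as CH2
Conditions: Pd(OAc)2 (5 mol %), PBu3 (20 mol %), HCO2NH4 (3 equiv), 1,4-dioxane, 80 °C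
Reagents that add atoms: none
Why: Tsuji-type formate hydrogenolysis of the allylic acetate with hydride delivery to the ring terminus, as in step 5.

Step 12
Reactants: 17 methylidene methyl ester
Product: 18 β,γ-unsaturated acid
Conditions: LiOH·H2O, THF–H2O (3:1), 0 °C; then dilute HCl
Reagents that add atoms: lithium hydroxide ([Li+].[OH-])
Why: Saponification of the methyl ester only (the tert-butyl acrylate ester survives), run cold to avoid moving the methylene into conjugation.

Step 13
Reactants: 18 β,γ-unsaturated acid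
Product: 21 allylic alcohol with the C1'=C10' alkene, via iodo-beta-lactone 19 (not isolated), via allylic iodide 20 (not isolated)
Conditions: I2, NaHCO3, MeCN–H2O, 0 °C; then 70 °C
Reagents that add atoms: iodine (II); water (O)
Why: Iodolactonisation (4-exo, cis-fused β-lactone), thermal decarboxylation by [2+2] cycloreversion and hydrolysis of the primary allylic iodide put the alkene exactly between C1' and C10' and the oxygen on C14', deliberately erasing the C1' stereocentre.

Step 14
Reactants: 21 allylic alcohol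
Product: 22 bis-TBDPS tert-butyl ester
Conditions: TBDPSCl, imidazole, DMF, rt
Reagents that add atoms: tert-butyl(chloro)diphenylsilane (CC(C)(C)[Si](Cl)(c1ccccc1)c1ccccc1)
Why: Standard silylation of the primary allylic alcohol so that fragment A cannot esterify itself in the coupling.

Step 15
Reactants: 22 bis-TBDPS tert-butyl ester
Product: 23 fragment A acid
Conditions: TFA–CH2Cl2 (1:4), 0 °C
Reagents that add atoms: none
Why: Acidolysis of the tert-butyl ester, which the TBDPS ethers and the trisubstituted alkenes tolerate at 0 °C.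

## Union and endgame

Step 16
Reactants: 9 C10/C14 diol; 23 fragment A acid
Product: 24 C14 ester
Conditions: MNBA, DMAP, Et3N, CH2Cl2, rt
Reagents that add atoms: none
Why: Shiina esterification acylates the primary C14 hydroxyl and leaves the tertiary C10 hydroxyl alone, and the tiglate-type E acid does not isomerise.

Step 17
Reactants: 24 C14 ester
Product: 25 seco diacid with free C15 hydroxyl
Conditions: TFA–CH2Cl2–H2O (20:79:1), 0 °C → rt
Reagents that add atoms: none
Why: Acidolysis removes both tert-butyl esters and the primary TBS ether, while the two TBDPS ethers and the C14 ester stay.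

Step 18
Reactants: 25 seco diacid
Product: 26 bis-TBDPS lactone
Conditions: MNBA, DMAP, Et3N, CH2Cl2 (2 mM, slow addition), rt
Reagents that add atoms: none
Why: Shiina macrolactonisation: only the C2 acid can reach the C15 hydroxyl (cis to C6 on the alkene) to close the seven-membered lactone, the E-disposed C3 acid cannot cyclise and is recovered as the acid on work-up.

Step 19
Reactants: 26 bis-TBDPS lactone
Product: 27 target CNP0361406.12
Conditions: HF·pyridine, pyridine–THF, 0 °C → rt
Reagents that add atoms: none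
Why: Fluoride desilylation of the two primary TBDPS ethers leaves esters, lactone, acid and tertiary alcohol untouched.

## Compound list

1 | (R)-(−)-α-phellandrene, (5R)-2-methyl-5-(propan-2-yl)cyclohexa-1,3-diene | CC(C)[C@H]1CC=C(C)C=C1 | starting material
2 | tert-butyl buta-2,3-dienoate | C=C=CC(=O)OC(C)(C)C | starting material
3 | tert-butyl 7-isopropyl-5-methyl-3-methylidenebicyclo[2.2.2]oct-5-ene-2-carboxylate; ester endo and isopropyl both syn to the C5=C6 bridge, ester carbon on the bridgehead next to CH(iPr) | CC(C)[C@H]1C[C@@H]2C(=C)[C@@H](C(=O)OC(C)(C)C)[C@H]1C=C2C | intermediate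
4 | ozonide (1,2,4-trioxolane) of 3 across the former C5=C6 bridge; the two trioxolane carbons as formed | CC(C)[C@H]1C[C@@H]2C(=C)[C@@H](C(=O)OC(C)(C)C)[C@H]1C3OC2(C)OO3 | intermediate (not isolated)
5 | tert-butyl 3-acetyl-6-formyl-2-methylidene-5-isopropylcyclohexane-1-carboxylate, substituents on C1, C3, C5, C6 all cis (CO2tBu on C1, CHO on C6, iPr on C7, Ac on C9 in target locants) | CC(C)[C@H]1C[C@@H](C(C)=O)C(=C)[C@@H](C(=O)OC(C)(C)C)[C@H]1C=O | intermediate
6 | as 5 with CHO replaced by (E)-CH=C(CH2OTBS)CO2tBu (ester trans to ring) | CC(C)[C@H]1C[C@@H](C(C)=O)C(=C)[C@@H](C(=O)OC(C)(C)C)[C@H]1/C=C(/C(=O)OC(C)(C)C)CO[Si](C)(C)C(C)(C)C | intermediate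
7 | as 6 with the C9 acetyl replaced by acetoxy, same configuration | CC(C)[C@H]1C[C@@H](OC(C)=O)C(=C)[C@@H](C(=O)OC(C)(C)C)[C@H]1/C=C(/C(=O)OC(C)(C)C)CO[Si](C)(C)C(C)(C)C | intermediate
8 | tert-butyl 2-[(E)-acrylate side chain]-6-methylidene-3-isopropylcyclohexane-1-carboxylate, 1,2,3-all-cis | CC(C)[C@H]1CCC(=C)[C@@H](C(=O)OC(C)(C)C)[C@H]1/C=C(/C(=O)OC(C)(C)C)CO[Si](C)(C)C(C)(C)C | intermediate
9 | diol of 8: C10 carries OH (trans to the C1, C6, C7 substituents) and CH2OH (cis to them) | CC(C)[C@H]1CC[C@@](O)(CO)[C@@H](C(=O)OC(C)(C)C)[C@H]1/C=C(/C(=O)OC(C)(C)C)CO[Si](C)(C)C(C)(C)C | intermediate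
10 | (S)-(+)-α-phellandrene, (5S)-2-methyl-5-(propan-2-yl)cyclohexa-1,3-diene | CC(C)[C@@H]1CC=C(C)C=C1 | starting material
11 | methyl buta-2,3-dienoate | C=C=CC(=O)OC | starting material
12 | methyl ester analogue of 3 in the mirror-image series | CC(C)[C@@H]1C[C@H]2C(=C)[C@H](C(=O)OC)[C@@H]1C=C2C | intermediate
13 | ozonide of 12 across the former bridge alkene | CC(C)[C@@H]1C[C@H]2C(=C)[C@H](C(=O)OC)[C@@H]1C3OC2(C)OO3 | intermediate (not isolated)
14 | methyl 3-acetyl-6-formyl-2-methylidene-5-isopropylcyclohexane-1-carboxylate, all-cis, mirror-image series of 5 | CC(C)[C@@H]1C[C@H](C(C)=O)C(=C)[C@H](C(=O)OC)[C@@H]1C=O | intermediate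
15 | as 14 with CHO replaced by (E)-CH=C(CH2OTBDPS)CO2tBu | CC(C)[C@@H]1C[C@H](C(C)=O)C(=C)[C@H](C(=O)OC)[C@@H]1/C=C(/C(=O)OC(C)(C)C)CO[Si](c1ccccc1)(c1ccccc1)C(C)(C)C | intermediate
16 | as 15 with the C9' acetyl replaced by acetoxy | CC(C)[C@@H]1C[C@H](OC(C)=O)C(=C)[C@H](C(=O)OC)[C@@H]1/C=C(/C(=O)OC(C)(C)C)CO[Si](c1ccccc1)(c1ccccc1)C(C)(C)C | intermediate
17 | methyl 2-[(E)-acrylate side chain]-6-methylidene-3-isopropylcyclohexane-1-carboxylate, 1,2,3-all-cis | CC(C)[C@@H]1CCC(=C)[C@H](C(=O)OC)[C@@H]1/C=C(/C(=O)OC(C)(C)C)CO[Si](c1ccccc1)(c1ccccc1)C(C)(C)C | intermediate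
18 | carboxylic acid of 17 (C2' acid, methylidene on C10') | CC(C)[C@@H]1CCC(=C)[C@H](C(=O)O)[C@@H]1/C=C(/C(=O)OC(C)(C)C)CO[Si](c1ccccc1)(c1ccccc1)C(C)(C)C | intermediate
19 | cis-fused iodo-β-lactone: C2' carbonyl–O–C10', CH2I on C10' | CC(C)[C@@H]1CC[C@]2(CI)OC(=O)[C@@H]2[C@@H]1/C=C(/C(=O)OC(C)(C)C)CO[Si](c1ccccc1)(c1ccccc1)C(C)(C)C | intermediate (not isolated)
20 | allylic iodide: cyclohexene with C1'=C10', CH2I on C10', side chain and isopropyl cis | CC(C)[C@@H]1CCC(CI)=C[C@@H]1/C=C(/C(=O)OC(C)(C)C)CO[Si](c1ccccc1)(c1ccccc1)C(C)(C)C | intermediate (not isolated)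
21 | tert-butyl (E)-2-(TBDPS-oxymethyl)-3-[3-(hydroxymethyl)-6-isopropylcyclohex-2-en-1-yl]acrylate, ring substituents cis as in 23 | CC(C)[C@@H]1CCC(CO)=C[C@@H]1/C=C(/C(=O)OC(C)(C)C)CO[Si](c1ccccc1)(c1ccccc1)C(C)(C)C | intermediate
22 | bis-TBDPS ether of 21 | CC(C)[C@@H]1CCC(CO[Si](c2ccccc2)(c2ccccc2)C(C)(C)C)=C[C@@H]1/C=C(/C(=O)OC(C)(C)C)CO[Si](c1ccccc1)(c1ccccc1)C(C)(C)C | intermediate
23 | (E)-2-(TBDPS-oxymethyl)-3-[(1R,6S)-3-(TBDPS-oxymethyl)-6-isopropylcyclohex-2-en-1-yl]acrylic acid (fragment A) | CC(C)[C@@H]1CCC(CO[Si](c2ccccc2)(c2ccccc2)C(C)(C)C)=C[C@@H]1/C=C(/C(=O)O)CO[Si](c1ccccc1)(c1ccccc1)C(C)(C)C | intermediate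
24 | 9 acylated on the C14 oxygen by 23; C10 hydroxyl free | CC(C)[C@H]1CC[C@@](O)(COC(=O)/C(=C/[C@H]2C=C(CO[Si](c3ccccc3)(c3ccccc3)C(C)(C)C)CC[C@H]2C(C)C)CO[Si](c2ccccc2)(c2ccccc2)C(C)(C)C)[C@@H](C(=O)OC(C)(C)C)[C@H]1/C=C(/C(=O)OC(C)(C)C)CO[Si](C)(C)C(C)(C)C | intermediate
25 | seco diacid: C2 and C3 acids and C15 hydroxyl free, fragment A still bis-TBDPS | CC(C)[C@H]1CC[C@@](O)(COC(=O)/C(=C/[C@H]2C=C(CO[Si](c3ccccc3)(c3ccccc3)C(C)(C)C)CC[C@H]2C(C)C)CO[Si](c2ccccc2)(c2ccccc2)C(C)(C)C)[C@@H](C(=O)O)[C@H]1/C=C(/C(=O)O)CO | intermediate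
26 | bis-TBDPS ether of the target (ε-lactone closed, cis ring fusion) | CC(C)[C@H]1CC[C@@](O)(COC(=O)/C(=C/[C@H]2C=C(CO[Si](c3ccccc3)(c3ccccc3)C(C)(C)C)CC[C@H]2C(C)C)CO[Si](c2ccccc2)(c2ccccc2)C(C)(C)C)[C@H]2C(=O)OCC(C(=O)O)=C[C@@H]12 | intermediate
27 | (5aR,6R,9S,9aS)-9-hydroxy-9-[({(2E)-2-(hydroxymethyl)-3-[(1R,6S)-3-(hydroxymethyl)-6-(propan-2-yl)cyclohex-2-en-1-yl]prop-2-enoyl}oxy)methyl]-1-oxo-6-(propan-2-yl)-1,3,5a,6,7,8,9,9a-octahydro-2-benzoxepine-4-carboxylic acid | CC(C)[C@H]1CC[C@@](O)(COC(=O)/C(=C/[C@H]2C=C(CO)CC[C@H]2C(C)C)CO)[C@H]2C(=O)OCC(C(=O)O)=C[C@@H]12 | target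

## Step count and risk

Total steps: 19. Longest linear sequence: 13 (steps 7–15, then 16–19).

Steps most likely to fail:

Step 2 (ozone must spare the exocyclic methylene). Fallback: set out from 3 and epoxidise only the more nucleophilic trisubstituted bridge alkene (mCPBA, NaHCO3, CH2Cl2, 0 °C) to the bridge epoxide F1; cleave it with H5IO6 (THF–H2O, 0 °C → rt) straight to keto aldehyde 5, where the route is rejoined.

Step 4 (Baeyer–Villiger of a methyl ketone beside an alkene, tert-butyl esters and a silyl ether). Fallback: set out from 6 and condense the ketone with NH2OH·HCl/NaOAc (EtOH) to the ketoxime F2. A Beckmann fragmentation (TsCl, pyridine, LiCl, 0 → 40 °C) expels acetonitrile because C9 leaves as an allyl cation, and chloride traps it as the allylic chloride F3 (its C9-chloro isomer behaves the same). The unchanged Pd(OAc)2/PBu3/HCO2NH4 hydrogenolysis then delivers 8, where the route is rejoined.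

Step 18 (seven-membered lactonisation of a diacid by acyl activation). Fallback: set out from 24 and remove only the primary TBS ether (HF·pyridine, pyridine–THF, 0 °C) to give the allylic alcohol F4. Convert it into the allylic bromide F5 (CBr4, PPh3, CH2Cl2, 0 °C), cleave both tert-butyl esters (TFA–CH2Cl2) to the bromo diacid F6, and close the ring by carboxylate O-alkylation (Cs2CO3, DMF, 2 mM); only the C2 carboxylate can reach C15. This gives 26, where the route is rejoined.

Further compounds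
F1 | step 2 | bridge epoxide of 3 (oxirane across the former C5=C6 of the bicycle, methylidene untouched; oxirane face not defined) | CC(C)[C@H]1C[C@@H]2C(=C)[C@@H](C(=O)OC(C)(C)C)[C@H]1C3OC23C
F2 | step 4 | ketoxime of 6 (C9 bears C(CH3)=NOH) | CC(C)[C@H]1C[C@@H](C(C)=NO)C(=C)[C@@H](C(=O)OC(C)(C)C)[C@H]1/C=C(/C(=O)OC(C)(C)C)CO[Si](C)(C)C(C)(C)C
F3 | step 4 | allylic chloride: C9=C10 alkene with CH2Cl on C10, other groups as in 8 | CC(C)[C@H]1CC=C(CCl)[C@@H](C(=O)OC(C)(C)C)[C@H]1/C=C(/C(=O)OC(C)(C)C)CO[Si](C)(C)C(C)(C)C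
F4 | step 18 | 24 with the C15 hydroxyl free (TBS removed) | CC(C)[C@H]1CC[C@@](O)(COC(=O)/C(=C/[C@H]2C=C(CO[Si](c3ccccc3)(c3ccccc3)C(C)(C)C)CC[C@H]2C(C)C)CO[Si](c2ccccc2)(c2ccccc2)C(C)(C)C)[C@@H](C(=O)OC(C)(C)C)[C@H]1/C=C(/C(=O)OC(C)(C)C)CO
F5 | step 18 | C15 allylic bromide of F4 | CC(C)[C@H]1CC[C@@](O)(COC(=O)/C(=C/[C@H]2C=C(CO[Si](c3ccccc3)(c3ccccc3)C(C)(C)C)CC[C@H]2C(C)C)CO[Si](c2ccccc2)(c2ccccc2)C(C)(C)C)[C@@H](C(=O)OC(C)(C)C)[C@H]1/C=C(/C(=O)OC(C)(C)C)CBr
F6 | step 18 | bromo diacid (C2 and C3 acids free, C15 bromide) | CC(C)[C@H]1CC[C@@](O)(COC(=O)/C(=C/[C@H]2C=C(CO[Si](c3ccccc3)(c3ccccc3)C(C)(C)C)CC[C@H]2C(C)C)CO[Si](c2ccccc2)(c2ccccc2)C(C)(C)C)[C@@H](C(=O)O)[C@H]1/C=C(/C(=O)O)CBr
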